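**Strategy.** The oxolane ring (O1, C2 aryl, C3 CH2O-ester, C4 benzylidene, C5 OCH2) is closed at C4–C5 by an oxonium-Prins cyclisation. It exploits that C4 is the β-carbon of a para-oxygenated styrene, a phenylogous enol ether, and that C5 is a formaldehyde carbon on O1. The precursor is an acyclic methoxymethyl ether of a syn-aldol-derived homoallylic alcohol that already carries both stereocentres and the benzoate. Ionisation gives an O1=C5 oxocarbenium ion; C4 attacks it, and the aryl-stabilised cation loses H-4, so the ring and the (Z)-alkene, aryl beside the unsubstituted C5, arise in one operation.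

Key step: step 9

Remark: Ar = 4-(tert-butyldimethylsilyloxy)-3-methoxyphenyl, TBS = tert-butyldimethylsilyl; the target is read as (2R,3S,4Z), with the 2-aryl and 3-CH2O groups trans and the benzylidene aryl group on the C5 side.

**Step 1**
Reactants: 1 vanillin
Product: 2 4-(tert-butyldimethylsilyloxy)-3-methoxybenzaldehyde
Conditions: TBSCl, imidazole, DMF, rt
Reagents that add atoms: tert-butyldimethylsilyl chloride, CC(C)(C)[Si](C)(C)Cl
Why: Imidazole-promoted silylation of the phenol should be clean and leaves the aldehyde untouched.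

**Step 2**
Reactants: 2 4-(tert-butyldimethylsilyloxy)-3-methoxybenzaldehyde; 3 (2-carboxyethyl)triphenylphosphonium bromide
Product: 5 (E)-4-Ar-but-3-enoic acid, via carboxylate ylide 4 (not isolated)
Conditions: NaN(SiMe3)2 (2.1 equiv), THF, −20 °C; then 2, −20 °C → rt; cold 1 M HCl to pH 3
Reagents that add atoms: none
Why: Wittig olefination with a carboxylate-bearing ylide, which with aromatic aldehydes should give the E β,γ-unsaturated acid, the alkene staying in conjugation with the arene.

**Step 3**
Reactants: 5 (E)-4-Ar-but-3-enoic acid; 6 (R)-4-benzyl-1,3-oxazolidin-2-one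
Product: 8 (R)-4-benzyl-3-[(E)-4-Ar-but-3-enoyl]-1,3-oxazolidin-2-one, via pivalic mixed anhydride 7 (not isolated)
Conditions: t-BuCOCl, Et3N, THF, −20 °C; then 6, LiCl, −20 °C → rt
Reagents that add atoms: none
Why: N-acylation of the oxazolidinone through the mixed anhydride is mild enough to leave the styrene position and geometry unchanged.

**Step 4**
Reactants: 8 (R)-4-benzyl-3-[(E)-4-Ar-but-3-enoyl]-1,3-oxazolidin-2-one; 2 4-(tert-butyldimethylsilyloxy)-3-methoxybenzaldehyde
Product: 10 (R)-4-benzyl-3-[(2R,3E)-4-Ar-2-[(R)-Ar(hydroxy)methyl]but-3-enoyl]-1,3-oxazolidin-2-one, via Z boron enolate 9 (not isolated)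
Conditions: Bu2BOTf, i-Pr2NEt, CH2Cl2, −78 → 0 °C; then 2, −78 → 0 °C; pH 7 buffer, MeOH, 30% H2O2, 0 °C
Reagents that add atoms: none
Why: Evans syn aldol, in which the Z boron enolate should react at its α-carbon through a closed chair transition state on the face away from the benzyl group of the (R)-auxiliary, setting the future C3 and C2 as the (2R,3R) syn pair.

**Step 5**
Reactants: 10 syn aldol imide
Product: 11 (1R,2S)-1-Ar-2-[(E)-2-Ar-ethenyl]propane-1,3-diol
Conditions: LiBH4, MeOH (1.5 equiv), THF, 0 °C; aq. NH4Cl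
Reagents that add atoms: none
Why: Reductive removal of the auxiliary by LiBH4 should reduce only the imide carbonyl, without epimerisation and without touching the aryl silyl ethers or the alkene.

**Step 6**
Reactants: 12 4-hydroxybenzoic acid
Product: 14 4-(tert-butyldimethylsilyloxy)benzoic acid, via silyl ester 13 (not isolated)
Conditions: TBSCl (2.3 equiv), imidazole, DMF, rt; then AcOH/THF/H2O, rt
Reagents that add atoms: tert-butyldimethylsilyl chloride, CC(C)(C)[Si](C)(C)Cl
Why: Exhaustive silylation followed by selective hydrolysis of the labile silyl ester should leave the more robust aryl silyl ether.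

**Step 7**
Reactants: 11 (1R,2S)-diol; 14 4-(tert-butyldimethylsilyloxy)benzoic acid
Product: 15 (2S,3E)-4-Ar-2-[(R)-Ar(hydroxy)methyl]but-3-en-1-yl 4-(tert-butyldimethylsilyloxy)benzoate
Conditions: EDC·HCl, DMAP (0.1 equiv), CH2Cl2, −10 → 0 °C
Reagents that add atoms: none
Why: Steglich esterification should acylate the unhindered primary hydroxyl much faster than the hindered secondary benzylic one.

**Step 8**
Reactants: 15 primary benzoate
Product: 16 (2S,3E)-4-Ar-2-[(R)-Ar(methoxymethoxy)methyl]but-3-en-1-yl 4-(tert-butyldimethylsilyloxy)benzoate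
Conditions: MOMCl, i-Pr2NEt, Bu4NI (cat.), CH2Cl2, 0 °C → rt
Reagents that add atoms: chloromethyl methyl ether, COCCl
Why: O-alkylation of the secondary alcohol with MOMCl under an amine base (acetal formation) avoids alkoxide formation and hence acyl migration, and installs the formaldehyde carbon that becomes C5.

**Step 9**
Reactants: 16 methoxymethyl ether
Product: 19 [(2R,3S,4Z)-2-Ar-4-(Ar-methylidene)oxolan-3-yl]methyl 4-(tert-butyldimethylsilyloxy)benzoate, via oxocarbenium triflate 17 (not isolated), via benzylic cation triflate 18 (not isolated)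
Conditions: Me3SiOTf (1.3 equiv), 2,6-di-tert-butyl-4-methylpyridine (2 equiv), CH2Cl2, −78 → −30 °C; Et3N, aq. NaHCO3
Reagents that add atoms: none
Why: Me3SiOTf silylates the unhindered methoxy oxygen of the acetal and expels Me3SiOMe, giving the O1=C5H2 oxocarbenium ion 17, whose carbon is attacked by the styrene β-carbon (C4) to give the 4-silyloxybenzyl cation 18, which loses H-4 to the pyridine base. This is an oxonium-Prins (acetal-initiated cation–olefin) cyclisation ended by proton loss, closest to the Prins closure of aryl-substituted homoallylic acetals to oxolanes and to the acetal–vinylsilane route to 3-alkylideneoxolanes. The oxolane closes in a five-membered mode that is exo for the alkene and endo for the C=O+ bond, whereas the six-membered mode would place the charge on unstabilised C4. No stereocentre is made, since C2 and C3 come unchanged from the aldol and C4 returns to sp2; the Z geometry should follow from the conformer of 18 that aligns C4–H with the empty orbital by the smaller rotation and with less allylic 1,3-strain, which puts the aryl group beside C5 and not beside C3. The step needs ionisation at the acetal and not at the benzylic C2–O bond, and attack by C4 rather than by the ring on C2 or a 2-oxonia-Cope fragmentation; low temperature, the hindered base and the high nucleophilicity of the para-silyloxystyrene should secure this. The CH2O group on C3 is already an ester and cannot capture the cation.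

**Step 10**
Reactants: 19 tris-silyl ether
Product: 20 [(2R,3S,4Z)-2-(4-hydroxy-3-methoxyphenyl)-4-[(4-hydroxy-3-methoxyphenyl)methylidene]oxolan-3-yl]methyl 4-hydroxybenzoate
Conditions: Bu4NF (3.3 equiv), AcOH (3.5 equiv), THF, 0 °C
Reagents that add atoms: none
Why: Fluoride-mediated desilylation should cleave the three aryl silyl ethers rapidly, and the acetic acid buffer protects the ester and the phenolic styrene.

**Compound list**
1 | vanillin (4-hydroxy-3-methoxybenzaldehyde) | COc1cc(C=O)ccc1O | starting material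
2 | 4-(tert-butyldimethylsilyloxy)-3-methoxybenzaldehyde | COc1cc(C=O)ccc1O[Si](C)(C)C(C)(C)C | intermediate
3 | (2-carboxyethyl)triphenylphosphonium bromide | OC(=O)CC[P+](c1ccccc1)(c1ccccc1)c1ccccc1.[Br-] | starting material
4 | sodium 3-(triphenylphosphoranylidene)propanoate (carboxylate ylide, not isolated) | [Na+].[O-]C(=O)CC=P(c1ccccc1)(c1ccccc1)c1ccccc1 | intermediate
5 | (E)-4-Ar-but-3-enoic acid | COc1cc(/C=C/CC(=O)O)ccc1O[Si](C)(C)C(C)(C)C | intermediate
6 | (R)-4-benzyl-1,3-oxazolidin-2-one | O=C1N[C@H](Cc2ccccc2)CO1 | starting material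
7 | pivalic mixed anhydride of 5 (not isolated) | COc1cc(/C=C/CC(=O)OC(=O)C(C)(C)C)ccc1O[Si](C)(C)C(C)(C)C | intermediate
8 | (R)-4-benzyl-3-[(E)-4-Ar-but-3-enoyl]-1,3-oxazolidin-2-one | COc1cc(/C=C/CC(=O)N2[C@H](Cc3ccccc3)COC2=O)ccc1O[Si](C)(C)C(C)(C)C | intermediate
9 | Z dibutylboron enolate of 8 (not isolated) | CCCCB(CCCC)O/C(=C\C=C\c1ccc(O[Si](C)(C)C(C)(C)C)c(OC)c1)N1[C@H](Cc2ccccc2)COC1=O | intermediate
10 | (R)-4-benzyl-3-[(2R,3E)-4-Ar-2-[(R)-Ar(hydroxy)methyl]but-3-enoyl]-1,3-oxazolidin-2-one | O=C(N1[C@H](Cc2ccccc2)COC1=O)[C@H](/C=C/c1ccc(O[Si](C)(C)C(C)(C)C)c(OC)c1)[C@@H](O)c1ccc(O[Si](C)(C)C(C)(C)C)c(OC)c1 | intermediate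
11 | (1R,2S)-1-Ar-2-[(E)-2-Ar-ethenyl]propane-1,3-diol | OC[C@H](/C=C/c1ccc(O[Si](C)(C)C(C)(C)C)c(OC)c1)[C@@H](O)c1ccc(O[Si](C)(C)C(C)(C)C)c(OC)c1 | intermediate
12 | 4-hydroxybenzoic acid | OC(=O)c1ccc(O)cc1 | starting material
13 | tert-butyldimethylsilyl 4-(tert-butyldimethylsilyloxy)benzoate (not isolated) | CC(C)(C)[Si](C)(C)OC(=O)c1ccc(O[Si](C)(C)C(C)(C)C)cc1 | intermediate
14 | 4-(tert-butyldimethylsilyloxy)benzoic acid | OC(=O)c1ccc(O[Si](C)(C)C(C)(C)C)cc1 | intermediate
15 | (2S,3E)-4-Ar-2-[(R)-Ar(hydroxy)methyl]but-3-en-1-yl 4-(tert-butyldimethylsilyloxy)benzoate | O=C(OC[C@H](/C=C/c1ccc(O[Si](C)(C)C(C)(C)C)c(OC)c1)[C@@H](O)c1ccc(O[Si](C)(C)C(C)(C)C)c(OC)c1)c1ccc(O[Si](C)(C)C(C)(C)C)cc1 | intermediate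
16 | (2S,3E)-4-Ar-2-[(R)-Ar(methoxymethoxy)methyl]but-3-en-1-yl 4-(tert-butyldimethylsilyloxy)benzoate | O=C(OC[C@H](/C=C/c1ccc(O[Si](C)(C)C(C)(C)C)c(OC)c1)[C@@H](OCOC)c1ccc(O[Si](C)(C)C(C)(C)C)c(OC)c1)c1ccc(O[Si](C)(C)C(C)(C)C)cc1 | intermediate
17 | oxocarbenium triflate from 16, CH2=O+ on the benzylic oxygen (not isolated) | O=C(OC[C@H](/C=C/c1ccc(O[Si](C)(C)C(C)(C)C)c(OC)c1)[C@@H]([O+]=C)c1ccc(O[Si](C)(C)C(C)(C)C)c(OC)c1)c1ccc(O[Si](C)(C)C(C)(C)C)cc1.[O-]S(=O)(=O)C(F)(F)F | intermediate
18 | cyclised 4-silyloxybenzyl cation triflate, C4 epimers (not isolated) | COc1cc([CH+]C2CO[C@@H](c3ccc(O[Si](C)(C)C(C)(C)C)c(OC)c3)[C@@H]2COC(=O)c2ccc(O[Si](C)(C)C(C)(C)C)cc2)ccc1O[Si](C)(C)C(C)(C)C.[O-]S(=O)(=O)C(F)(F)F | intermediate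
19 | [(2R,3S,4Z)-2-Ar-4-(Ar-methylidene)oxolan-3-yl]methyl 4-(tert-butyldimethylsilyloxy)benzoate | COc1cc(/C=C2\CO[C@@H](c3ccc(O[Si](C)(C)C(C)(C)C)c(OC)c3)[C@@H]2COC(=O)c2ccc(O[Si](C)(C)C(C)(C)C)cc2)ccc1O[Si](C)(C)C(C)(C)C | intermediate
20 | [(2R,3S,4Z)-2-(4-hydroxy-3-methoxyphenyl)-4-[(4-hydroxy-3-methoxyphenyl)methylidene]oxolan-3-yl]methyl 4-hydroxybenzoate (CNP0134275.2) | COc1cc(/C=C2\CO[C@@H](c3ccc(O)c(OC)c3)[C@@H]2COC(=O)c2ccc(O)cc2)ccc1O | target

**Step count.** Total: 10 steps. Longest linear sequence: 9 steps (steps 1–5 and 7–10); step 6 is a one-step side branch.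

**Steps most likely to fail**

Step 9. The acetal may ionise at the benzylic C2–O bond or fragment by a 2-oxonia-Cope path instead of closing at C4. The benzylic cation may also be captured (by triflate, by methoxide or by the neighbouring arene) instead of losing H-4, or lose it with incomplete Z selectivity. The fallback sets out from 16 and comes back at 19, and separates ring closure from alkene formation. SnBr4 in CH2Cl2 at −78 °C would close the same C4–C5 bond with capture of the cation by bromide, giving [(2R,3S)-2-Ar-4-[Ar(bromo)methyl]oxolan-3-yl]methyl 4-(tert-butyldimethylsilyloxy)benzoate F1 as a diastereomer mixture that is used crude. DBU in toluene would then remove HBr; the easily ionised 4-silyloxybenzyl bromide should give the more stable Z alkene 19.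

Step 4. The styryl-substituted dienolate may react through its γ-carbon or let the alkene migrate during enolisation, and the electron-rich benzylic aldolate may undergo retro-aldol cleavage on work-up. The fallback sets out from 6 and 2 and comes back at 10, and attaches the second aryl ring only after the aldol. Compound 6 would be acylated with but-3-enoic acid (t-BuCOCl, Et3N, LiCl) to (R)-4-benzyl-3-(but-3-enoyl)-1,3-oxazolidin-2-one F2. The same boron aldol with 2 should give (R)-4-benzyl-3-[(2R)-2-[(R)-Ar(hydroxy)methyl]but-3-enoyl]-1,3-oxazolidin-2-one F3. Aldehyde 2 would be methylenated (Ph3PCH3Br, KOt-Bu, THF) to tert-butyl(2-methoxy-4-vinylphenoxy)dimethylsilane F4. Cross-metathesis of F3 with excess F4 (second-generation Hoveyda–Grubbs catalyst, CH2Cl2, 40 °C) should then give the E styrene 10.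

Step 7. Acylation may occur at the secondary hydroxyl or twice, and the acyl group may migrate from the primary to the secondary oxygen. The fallback sets out from 11 and comes back at 15, and activates the alcohol instead of the acid. A Mitsunobu esterification of 11 with 14 (PPh3, diisopropyl azodicarboxylate, THF, 0 °C) forms the alkoxyphosphonium ion only at the unhindered primary carbinol, so the ester should form there alone; no new compound is made.

**Further compounds**
F1 | step 9 | [(2R,3S)-2-Ar-4-[Ar(bromo)methyl]oxolan-3-yl]methyl 4-(tert-butyldimethylsilyloxy)benzoate (diastereomer mixture) | COc1cc(C(Br)C2CO[C@@H](c3ccc(O[Si](C)(C)C(C)(C)C)c(OC)c3)[C@@H]2COC(=O)c2ccc(O[Si](C)(C)C(C)(C)C)cc2)ccc1O[Si](C)(C)C(C)(C)C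
F2 | step 4 | (R)-4-benzyl-3-(but-3-enoyl)-1,3-oxazolidin-2-one | C=CCC(=O)N1[C@H](Cc2ccccc2)COC1=O
F3 | step 4 | (R)-4-benzyl-3-[(2R)-2-[(R)-Ar(hydroxy)methyl]but-3-enoyl]-1,3-oxazolidin-2-one | O=C(N1[C@H](Cc2ccccc2)COC1=O)[C@H](C=C)[C@@H](O)c1ccc(O[Si](C)(C)C(C)(C)C)c(OC)c1
F4 | step 4 | tert-butyl(2-methoxy-4-vinylphenoxy)dimethylsilane | COc1cc(C=C)ccc1O[Si](C)(C)C(C)(C)C
F0 | step 7 | none | none
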